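The route rests on opening the O1–C6 bond of the 4H-pyran-4-one ring. Ring atom C6, the carbon bonded to O1, carries a bromine and sits beside brominated C5. This pair is read as a Br2C=C(Br)–C(=O) unit that has given up one bromide. In a single operation the enol oxygen on chain carbon C5 of an open C8 chain adds to the CBr2 terminus and bromide leaves. This closes the only ring and delivers the target with all three bromines and the propanoyl group in place. The precursor is 1,1,2,4-tetrabromooct-1-ene-3,5,6-trione. It is reached by acylating a C6-ketal-masked methyl ketone with tribromoacryloyl chloride, brominating C4 and unmasking C6.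

Key step: step 8

Remark 1: the target has no stereocentre and no stereogenic double bond, so it is one achiral compound. The only stereocentre met on the way (chain C4 of the two open-chain tetrabromides) is racemic, enolisable and becomes sp2 in the key step.
Remark 2: open-chain compounds are numbered C1 (CBr2) to C8 (CH3). On ring closure chain C1, C2, C3, C4, C5 and the oxygen on C5 become ring C6, C5, C4, C3, C2 and O1.
Remark 3: monoketalisation of pentane-2,3-dione would favour the less hindered acetyl carbonyl, which is the wrong one, so the ketal ketone is built from methyl 2-oxobutanoate, where the ketal position is unambiguous.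

Step 1
Reactants: 1 methyl 2-oxobutanoate
Product: 2 methyl 2,2-dimethoxybutanoate
Conditions: HC(OMe)3, cat. H2SO4, MeOH, reflux; neutralise (NaOMe), distil
Reagents that add atoms: trimethyl orthoformate COC(OC)OC; methanol CO (exchanges with the orthoester)
Why: Acid-catalysed ketalisation driven by the orthoester as water scavenger works well on the activated keto group of 2-oxo esters (pyruvates are the model), and the ester carbonyl does not ketalise, so the mask sits on the future chain C6 without any regiochemical question.

Step 2
Reactants: 2 methyl 2,2-dimethoxybutanoate
Product: 4 3,3-dimethoxypentan-2-one, via Weinreb amide 3 (not isolated)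
Conditions: MeNHOMe·HCl, iPrMgCl, THF, −20 °C; then MeMgBr, 0 °C; aq. NH4Cl
Reagents that add atoms: methylmagnesium bromide C[Mg]Br (the new methyl group, later chain C4); N,O-dimethylhydroxylamine hydrochloride CNOC.Cl (atoms appear only in 3)
Why: One-pot Weinreb ketone synthesis, in which the chloromagnesium amide turns the ester into 3, MeMgBr adds only once because the N-methoxy chelate holds the tetrahedral adduct until the quench, and the ketal is inert to these basic reagents.

Step 3
Reactants: 5 propiolic acid
Product: 7 2,3,3-tribromoacrylic acid, via 3-bromopropiolic acid 6 (not isolated)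
Conditions: Br2 (1 equiv), aq. KOH, 0 °C; cold dil. H2SO4, extract (CH2Cl2), dry, do not concentrate; then Br2 (1.05 equiv), CH2Cl2, rt, ambient light
Reagents that add atoms: bromine BrBr
Why: Hypobromite bromination of the acidic terminal alkyne C–H followed by electrophilic addition of Br2 across the bromoalkyne are both classical for this acid, the alkene of 7 has two bromines on C3 and hence no geometry to control, and the lachrymatory, potentially unstable 6 stays in cold dilute solution.

Step 4
Reactants: 7 2,3,3-tribromoacrylic acid
Product: 8 2,3,3-tribromoacryloyl chloride
Conditions: (COCl)2, cat. DMF, CH2Cl2, 0 °C → rt; evaporate, use crude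
Reagents that add atoms: oxalyl chloride O=C(Cl)C(=O)Cl
Why: DMF-catalysed (Vilsmeier-type) acid chloride formation runs at or below room temperature, 7 has no α-hydrogen that could lead to a ketene, and the mild conditions keep chloride from exchanging with the vinylic bromines.

Step 5
Reactants: 4 3,3-dimethoxypentan-2-one; 8 2,3,3-tribromoacryloyl chloride
Product: 11 1,1,2-tribromo-6,6-dimethoxyoct-1-ene-3,5-dione, via lithium enolate 9 (not isolated), via lithium diketonate 10 (not isolated)
Conditions: 4 (2 equiv), LiHMDS (2 equiv), THF, −78 °C; 8 (1 equiv), −78 °C; AcOH quench at −78 °C
Reagents that add atoms: lithium hexamethyldisilazide [Li]N([Si](C)(C)C)[Si](C)(C)C (lithium appears only in 9 and 10)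
Why: Crossed Claisen-type C-acylation of a preformed lithium enolate, in which 4 can enolise only toward its methyl group, the acyl chloride carbon outcompetes the CBr2 terminus as electrophile at −78 °C, a second equivalent of 9 converts the acidic product into chelate 10, whose U shape keeps the C5 oxygen turned away from C1, and the cold acid quench releases 11 as its hydrogen-bonded enol.

Step 6
Reactants: 11 1,1,2-tribromo-6,6-dimethoxyoct-1-ene-3,5-dione
Product: 12 rac-1,1,2,4-tetrabromo-6,6-dimethoxyoct-1-ene-3,5-dione
Conditions: NBS (1.0 equiv), CH2Cl2, 0 °C, dark
Reagents that add atoms: N-bromosuccinimide O=C1CCC(=O)N1Br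
Why: Electrophilic α-bromination of a largely enolised 1,3-diketone at its central carbon by NBS needs no acid or base, the monobromide is less enolised and so resists a second bromination, the electron-poor tribromoalkene and the ketal are inert, and the new C4 stereocentre arises racemic and labile, which does not matter because it becomes sp2 in step 8.

Step 7
Reactants: 12 rac-1,1,2,4-tetrabromo-6,6-dimethoxyoct-1-ene-3,5-dione
Product: 13 rac-1,1,2,4-tetrabromooct-1-ene-3,5,6-trione
Conditions: TFA–H2O (9:1), CH2Cl2, 0 °C → rt; cold water wash, toluene azeotrope, use at once
Reagents that add atoms: water O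
Why: Acid-catalysed hydrolysis of an acyclic dimethyl ketal, the most labile ketal class and removable even next to a carbonyl group, proceeds in a medium that keeps the bromodiketone un-ionised and so holds ring closure back, and any closure that still takes place merely anticipates step 8.

Step 8
Reactants: 13 rac-1,1,2,4-tetrabromooct-1-ene-3,5,6-trione
Product: 15 3,5,6-tribromo-2-propanoyl-4H-pyran-4-one, via lutidinium enolate 14 (not isolated)
Conditions: 2,6-lutidine (1.05 equiv), 4 Å MS, dry CH2Cl2 (0.02 M), 0 °C → rt
Reagents that add atoms: 2,6-lutidine Cc1cccc(C)n1 (atoms appear only in the counter-ion of 14)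
Why: Lutidine removes the very acidic C4–H, which erases the C4 stereocentre and turns the labile C4–Br into an inert vinylic bromide, and with a non-chelating counter-ion 14 can rotate about C3–C4 until the C5 oxygen faces C1. That oxygen adds to the CBr2 carbon, the β-position of the C1=C2–C3=O enone, and the C2=C3 enolate so formed expels one of the two geminal bromides; an oxa-6π closure of the O=C5–C4=C3–C2=C1 tautomer followed by bromide loss describes the same event. The reaction type is nucleophilic vinylic substitution by oxygen within a β-halo enone, the process that turns o-hydroxyaryl β-halovinyl ketones into chromones and β-chlorovinyl ketones into pyran-4-ones. The one ring formed (O1, C2, C3, C4, C5, C6) closes 6-endo-trig, and no stereocentre is created. The selectivity needed is attack of the C5 oxygen on C1 over all other closures: C4 on C1 would give a four-membered ring and the C6 oxygen on C1 a seven-membered ring, while 5-exo hemiketalisation of the C3 oxygen onto the C6 carbonyl is reversible and is drained by the irreversible loss of bromide. The dry medium and the hindered, non-nucleophilic base shield the C5–C6 dicarbonyl from acyl cleavage and the product C6–Br, a vinylogous acyl bromide, from substitution, and high dilution disfavours intermolecular attack.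

Compound list
1 | methyl 2-oxobutanoate | CCC(=O)C(=O)OC | starting material
2 | methyl 2,2-dimethoxybutanoate | CCC(OC)(OC)C(=O)OC | intermediate
3 | N,2,2-trimethoxy-N-methylbutanamide (Weinreb amide, not isolated) | CCC(OC)(OC)C(=O)N(C)OC | intermediate
4 | 3,3-dimethoxypentan-2-one | CCC(OC)(OC)C(C)=O | intermediate
5 | propiolic acid | C#CC(=O)O | starting material
6 | 3-bromopropiolic acid (kept in solution, not isolated) | OC(=O)C#CBr | intermediate
7 | 2,3,3-tribromoacrylic acid | OC(=O)C(Br)=C(Br)Br | intermediate
8 | 2,3,3-tribromoacryloyl chloride | O=C(Cl)C(Br)=C(Br)Br | intermediate
9 | lithium 3,3-dimethoxypent-1-en-2-olate (not isolated) | [Li+].C=C([O-])C(CC)(OC)OC | intermediate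
10 | lithium (4Z)-1,1,2-tribromo-6,6-dimethoxy-3-oxoocta-1,4-dien-5-olate (chelate, not isolated) | [Li+].CCC(OC)(OC)/C([O-])=C/C(=O)C(Br)=C(Br)Br | intermediate
11 | 1,1,2-tribromo-6,6-dimethoxyoct-1-ene-3,5-dione (drawn as diketone, expected mainly as chelated enol) | CCC(OC)(OC)C(=O)CC(=O)C(Br)=C(Br)Br | intermediate
12 | rac-1,1,2,4-tetrabromo-6,6-dimethoxyoct-1-ene-3,5-dione (C4 racemic, labile) | CCC(OC)(OC)C(=O)C(Br)C(=O)C(Br)=C(Br)Br | intermediate
13 | rac-1,1,2,4-tetrabromooct-1-ene-3,5,6-trione (C4 racemic, labile; key-step precursor) | CCC(=O)C(=O)C(Br)C(=O)C(Br)=C(Br)Br | intermediate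
14 | 2,6-dimethylpyridinium (4E)-1,1,2,4-tetrabromo-3,6-dioxoocta-1,4-dien-5-olate (C5 oxygen cis to C3, not isolated) | CCC(=O)/C([O-])=C(\Br)C(=O)C(Br)=C(Br)Br.Cc1cccc(C)[nH+]1 | intermediate
15 | 3,5,6-tribromo-2-propanoyl-4H-pyran-4-one (achiral) | CCC(=O)c1oc(Br)c(Br)c(=O)c1Br | target

Total step count: 8. Longest linear sequence: 6 (steps 1, 2, 5, 6, 7, 8). The branch of steps 3 and 4 joins at step 5 and is equally long.

Steps most likely to fail

Step 8. The ring closure may be slow because the enolate is strongly stabilised and shares its C3 carbonyl with the acceptor. Three processes may then outrun it: acyl cleavage of the contiguous C5–C6 dicarbonyl by adventitious nucleophiles, transfer of positive bromine away from C4, and intermolecular vinylic substitution. The fallback sets out from 12 and comes back at 15, and it closes the ring while C6 is still a ketal. Treating 12 with 2,6-lutidine in MeCN should give 3,5,6-tribromo-2-(1,1-dimethoxypropyl)-4H-pyran-4-one F1 by the same oxygen-to-CBr2 addition–elimination. The substrate is now a plain 2-bromo-1,3-diketone, which has no 1,2-dicarbonyl to cleave or hemiketalise and carries a more electron-rich oxygen. The ketal of F1 is then removed by acidolysis in neat formic acid at room temperature. This water-poor method passes the methyl groups on to formate and so spares the C6–Br bond, giving 15.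

Step 5. Several processes may erode the C-acylation: O-acylation of the enolate, carbon attack at the CBr2 terminus, halophilic attack on a vinylic bromine, or ring closure of the chelate on warming before C4 is brominated. The fallback sets out from 8 and 4 and comes back at 11, and it replaces the acylation by an aldol addition and an oxidation. Acid chloride 8 is reduced with LiAlH(OtBu)3 in THF at −78 °C to 2,3,3-tribromoacrolein F2. Enolate 9, made from one equivalent of 4, adds to the aldehyde at −78 °C to give rac-1,1,2-tribromo-3-hydroxy-6,6-dimethoxyoct-1-en-5-one F3. This product is not acidic and cannot close to a pyranone. Dess–Martin oxidation of the β-hydroxy ketone F3 then gives 11.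

Step 7. Ionisation of a ketal flanked by an electron-poor carbonyl may be sluggish and call for stronger acid or longer times. Loss of bromine from C4 or addition of water at C1 may then set in. The fallback sets out from 11 and comes back at 13, and it inverts unmasking and bromination. Hydrolysis of 11 with aqueous TFA, at a stage where C4 carries no labile bromine and the chelated enol tolerates acid, should give 1,1,2-tribromooct-1-ene-3,5,6-trione F4. NBS in dry CH2Cl2 at 0 °C then brominates the far more enolised C4 in preference to C7. This delivers 13 in anhydrous solution, ready for step 8.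

Further compounds
F1 | step 8 | 3,5,6-tribromo-2-(1,1-dimethoxypropyl)-4H-pyran-4-one | CCC(OC)(OC)c1oc(Br)c(Br)c(=O)c1Br
F2 | step 5 | 2,3,3-tribromoacrolein | O=CC(Br)=C(Br)Br
F3 | step 5 | rac-1,1,2-tribromo-3-hydroxy-6,6-dimethoxyoct-1-en-5-one | CCC(OC)(OC)C(=O)CC(O)C(Br)=C(Br)Br
F4 | step 7 | 1,1,2-tribromooct-1-ene-3,5,6-trione | CCC(=O)C(=O)CC(=O)C(Br)=C(Br)Br
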